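The 14-membered carbocycle (numbered C1 = lactone O–CH, C2 = CH–OAc, C3 = CH–CH3, C11/C12 = epoxide, C14 = ring-fusion CH) is disconnected between C7 and C8. The key step exploits the tertiary allylic carbinol C7(CH3)(OH)–C8H=C9H of this ring, the retron of an alkenylmetal addition to a methyl ketone: an intramolecular Nozaki–Hiyama–Kishi reaction joins two electrophilic carbons, ketone C7 and (E)-alkenyl iodide C8, by chromium-mediated polarity reversal. One operation closes the macrocycle, creates the C7 stereocentre and conserves the E geometry. The precursor is an open chain already carrying the cis-fused α-methylene-γ-butyrolactone, the acetate and the epoxide.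

Key step: step 13

Remark: both enantiomers of the fructose-type Shi ketone are taken as available catalysts, commercial crotonaldehyde diethyl acetal is taken as its E isomer, and open-chain intermediates are discussed with the ring numbering of the target.

Step 1
Reactants: 1 ethynyltrimethylsilane; 2 propargyl bromide
Product: 4 1-(trimethylsilyl)penta-1,4-diyne, via alkynylmagnesium bromide 3 (not isolated)
Conditions: EtMgBr, THF, 0 °C to rt; CuCl (cat.), then 2, 50 °C
Reagents that add atoms: none
Why: Deprotonation gives the alkynyl Grignard reagent, which should couple with the propargylic bromide under copper catalysis (SN2 alkynyl–propargyl coupling) to give the skipped diyne with one terminus blocked by silicon.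

Step 2
Reactants: 4 1-(trimethylsilyl)penta-1,4-diyne
Product: 6 (E)-4-methyl-7-(trimethylsilyl)hept-3-en-6-yn-1-ol, via alkenyldimethylalane 5 (not isolated)
Conditions: Me3Al, Cp2ZrCl2 (cat.), CH2Cl2, 0 °C to rt; then n-BuLi, hexane/THF, −78 °C; oxirane, −78 to 0 °C; aq. NH4Cl
Reagents that add atoms: trimethylaluminium, C[Al](C)C; oxirane, C1CO1
Why: Zirconium-catalysed syn-carboalumination (Negishi carboalumination) of the free terminal alkyne places methyl on the internal and aluminium on the terminal carbon, and the derived alanate opens oxirane with retention, so the syn addition fixes the E-trisubstituted C11=C12 alkene; the silylated alkyne should not react.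

Step 3
Reactants: 6 (E)-4-methyl-7-(trimethylsilyl)hept-3-en-6-yn-1-ol
Product: 7 (E)-4-methylhept-3-en-6-yn-1-ol
Conditions: K2CO3, MeOH, rt
Reagents that add atoms: none
Why: Methanolysis of the alkynyl C–Si bond (protodesilylation) proceeds under conditions too mild to isomerise the skipped enyne.

Step 4
Reactants: 7 (E)-4-methylhept-3-en-6-yn-1-ol
Product: 9 (3E,6E)-7-iodo-4-methylhepta-3,6-dien-1-ol, via alkenylzirconocene chloride 8 (not isolated)
Conditions: Cp2Zr(H)Cl (2.2 equiv), THF, rt; then I2 (1.05 equiv), −78 to 0 °C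
Reagents that add atoms: iodine, II
Why: Hydrozirconation–iodination: one equivalent of hydride is consumed by the hydroxyl, the second adds syn to the terminal alkyne with zirconium on the terminal carbon, and iodinolysis with retention should give the (E)-alkenyl iodide while the trisubstituted alkene stays untouched.

Step 5
Reactants: 9 (3E,6E)-7-iodo-4-methylhepta-3,6-dien-1-ol
Product: 10 (3E,6E)-7-iodo-4-methylhepta-3,6-dienal
Conditions: Dess–Martin periodinane, NaHCO3, CH2Cl2, 0 °C; crude product used at once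
Reagents that add atoms: none
Why: Dess–Martin oxidation is neutral and fast, so the β,γ-unsaturated aldehyde should not move into conjugation and can be carried on without chromatography.

Step 6
Reactants: 10 (3E,6E)-7-iodo-4-methylhepta-3,6-dienal
Product: 11 methyl (5E,8E)-3-hydroxy-9-iodo-6-methyl-2-methylidenenona-5,8-dienoate
Conditions: i-Bu2AlH, N-methylmorpholine N-oxide, methyl propiolate, THF, 0 °C; then 10, 0 °C to rt
Reagents that add atoms: methyl propiolate, C#CC(=O)OC
Why: Hydroalumination of methyl propiolate gives an α-(methoxycarbonyl)vinylalane that adds 1,2 to the aldehyde (vinylalumination route to Morita–Baylis–Hillman adducts) without the amine base that would conjugate the enal; the new carbinol centre is racemic and disappears in step 7.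

Step 7
Reactants: 11 methyl (5E,8E)-3-hydroxy-9-iodo-6-methyl-2-methylidenenona-5,8-dienoate
Product: 12 methyl (2Z,5E,8E)-2-(bromomethyl)-9-iodo-6-methylnona-2,5,8-trienoate
Conditions: NBS, Me2S, CH2Cl2, 0 °C to rt
Reagents that add atoms: N-bromosuccinimide, O=C1CCC(=O)N1Br
Why: The hydroxyl is activated as an alkoxysulfonium ion and bromide attacks the methylene terminus (SN2′ bromination of a Morita–Baylis–Hillman alcohol), which should give the thermodynamically preferred (2Z)-bromide; its geometry is not critical because the allylindium species of step 10 equilibrates.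

Step 8
Reactants: 13 (E)-1,1-diethoxybut-2-ene
Product: 14 (2R,3S)-2-(diethoxymethyl)-3-methyloxirane
Conditions: ent-Shi ketone (1,2:4,5-di-O-isopropylidene-β-L-erythro-2,3-hexodiulo-2,6-pyranose, 0.3 equiv), Oxone (2KHSO5·KHSO4·K2SO4), K2CO3, Bu4NHSO4, MeCN/CH2(OMe)2/aq. Na2B4O7–Na2EDTA, 0 °C
Reagents that add atoms: Oxone (potassium peroxymonosulfate), [K+].[O-]S(=O)(=O)OO
Why: Shi asymmetric epoxidation of a trans-disubstituted alkene through the spiro dioxirane transition state; the L-configured ketone should deliver oxygen to the face that gives the (2R,3S)-epoxide (the D-ketone gives its mirror image), and the basic buffer preserves the acetal.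

Step 9
Reactants: 14 (2R,3S)-2-(diethoxymethyl)-3-methyloxirane; 15 2-(3-chloropropyl)-2-methyl-1,3-dioxolane
Product: 17 (2R,3S)-1,1-diethoxy-3-methyl-6-(2-methyl-1,3-dioxolan-2-yl)hexan-2-ol, via Grignard reagent 16 (not isolated)
Conditions: 15, Mg, THF, reflux; CuI (cat.), then 14, THF, −30 to 0 °C; aq. NH4Cl
Reagents that add atoms: none
Why: Copper-catalysed SN2 opening of the epoxide by the Grignard reagent should occur at the methyl-bearing carbon, remote from the hindering and inductively deactivating acetal, with inversion there and retention at the carbinol carbon, which fixes the syn relationship of the C2 oxygen and the C3 methyl group.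

Step 10
Reactants: 17 (2R,3S)-1,1-diethoxy-3-methyl-6-(2-methyl-1,3-dioxolan-2-yl)hexan-2-ol; 12 methyl (2Z,5E,8E)-2-(bromomethyl)-9-iodo-6-methylnona-2,5,8-trienoate
Product: 20 (4S,5R)-5-[(1R,2S)-1-hydroxy-2-methyl-6-oxoheptyl]-4-[(2E,5E)-6-iodo-3-methylhexa-2,5-dien-1-yl]-3-methylideneoxolan-2-one, via hydroxy keto aldehyde 18 (not isolated), via dihydroxy ester 19 (not isolated)
Conditions: 1 M HCl, THF/H2O, rt; NaHCO3 to pH 6; 12, In (powder), THF/H2O, rt; then HCl to pH 1, rt
Reagents that add atoms: water, O
Why: Aqueous acid unmasks the α-hydroxy aldehyde and the ketone; in the indium-mediated Barbier allylation (Dreiding–Schmidt-type lactone synthesis) the allylindium from 12 attacks through its γ-carbon the aldehyde held in a five-membered chelate between trivalent indium, the free α-hydroxyl and the carbonyl oxygen, from the face opposite the C3 side chain, which should set C1 syn to the C2 hydroxyl and, through the cyclic transition state of the (Z)-configured reagent, C14 syn to C1 (cis-lactone), the ketone being far less reactive than the chelated aldehyde; acid then closes the five-membered lactone through the C1 hydroxyl in preference to the six-membered one through the C2 hydroxyl.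

Step 11
Reactants: 20 (4S,5R)-5-[(1R,2S)-1-hydroxy-2-methyl-6-oxoheptyl]-4-[(2E,5E)-6-iodo-3-methylhexa-2,5-dien-1-yl]-3-methylideneoxolan-2-one
Product: 21 (1R,2S)-1-[(2R,3S)-3-[(2E,5E)-6-iodo-3-methylhexa-2,5-dien-1-yl]-4-methylidene-5-oxooxolan-2-yl]-2-methyl-6-oxoheptyl acetate
Conditions: Ac2O, pyridine, DMAP (cat.), CH2Cl2, 0 °C to rt
Reagents that add atoms: acetic anhydride, CC(=O)OC(C)=O
Why: Nucleophile-catalysed acylation of the only free hydroxyl; ketone, lactone and alkenyl iodide are inert.

Step 12
Reactants: 21 (1R,2S)-1-[(2R,3S)-3-[(2E,5E)-6-iodo-3-methylhexa-2,5-dien-1-yl]-4-methylidene-5-oxooxolan-2-yl]-2-methyl-6-oxoheptyl acetate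
Product: 22 (1R,2S)-1-[(2R,3S)-3-{[(2R,3R)-3-[(E)-3-iodoprop-2-en-1-yl]-3-methyloxiran-2-yl]methyl}-4-methylidene-5-oxooxolan-2-yl]-2-methyl-6-oxoheptyl acetate
Conditions: Shi ketone (1,2:4,5-di-O-isopropylidene-β-D-erythro-2,3-hexodiulo-2,6-pyranose, 0.3–0.5 equiv), Oxone (2KHSO5·KHSO4·K2SO4), K2CO3, Bu4NHSO4, MeCN/CH2(OMe)2/aq. Na2B4O7–Na2EDTA (pH ≈ 10), 0 °C
Reagents that add atoms: Oxone (potassium peroxymonosulfate), [K+].[O-]S(=O)(=O)OO
Why: Shi asymmetric epoxidation: the electrophilic chiral dioxirane should attack only the electron-rich trisubstituted C11=C12 alkene (the α-methylene lactone and the alkenyl iodide are electron-poor), and the spiro transition state of the D-ketone should give the (11R,12R)-epoxide under reagent control, the nearest stereocentre being two atoms away; the substrate's own dialkyl ketone is a much weaker dioxirane precursor than the catalyst.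

Step 13
Reactants: 22 (1R,2S)-1-[(2R,3S)-3-{[(2R,3R)-3-[(E)-3-iodoprop-2-en-1-yl]-3-methyloxiran-2-yl]methyl}-4-methylidene-5-oxooxolan-2-yl]-2-methyl-6-oxoheptyl acetate
Product: 23 target cembranolide CNP0202356.4
Conditions: CrCl2 (15 equiv), NiCl2 (0.15 equiv), degassed DMSO/THF, slow addition of 22 to 0.002 M, rt to 40 °C
Reagents that add atoms: none
Why: Zerovalent nickel, formed from NiCl2 by CrCl2, inserts into the C8–I bond with retention and passes the (E)-alkenyl group to trivalent chromium; the alkenylchromium then adds to the C7 ketone through a four-centred, chromium–oxygen bound transition state and gives the chromium alkoxide of 23 (Nozaki–Hiyama–Kishi reaction). The closest known reactions are Nozaki–Hiyama–Kishi macrocyclisations of alkenyl iodides onto aldehydes and intramolecular alkenylchromium additions to ketones, which are slower but here face no competing aldehyde. The 14-membered carbocycle closes in the 14-exo-trig mode, helped by high dilution and by the three rigid elements of the chain (cis-lactone, trans-epoxide, E-alkene). The new C7 stereocentre is under substrate control: the target needs attack on the Re face of the ketone, expected from a macrocyclic transition state in which the bulky solvated chromium alkoxide points to the periphery and the methyl group lies near the ring plane, with the C1, C2, C3 and C14 stereocentres and the epoxide deciding which of the two such arrangements is free of strain; this prediction is the least secure element of the route. The step needs chemoselectivity for the ketone over acetate, lactone, enoate and epoxide, which the low basicity and high oxophilicity of alkenylchromium should secure, and retention of the E geometry, which the stereospecific nickel-to-chromium transfer secures.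

Compound list
1 | ethynyltrimethylsilane | C#C[Si](C)(C)C | starting material
2 | propargyl bromide (3-bromoprop-1-yne) | BrCC#C | starting material
3 | [(trimethylsilyl)ethynyl]magnesium bromide | C[Si](C)(C)C#C[Mg]Br | intermediate
4 | 1-(trimethylsilyl)penta-1,4-diyne | C[Si](C)(C)C#CCC#C | intermediate
5 | (E)-dimethyl[2-methyl-5-(trimethylsilyl)pent-1-en-4-yn-1-yl]alane | C[Al](C)/C=C(\C)CC#C[Si](C)(C)C | intermediate
6 | (E)-4-methyl-7-(trimethylsilyl)hept-3-en-6-yn-1-ol | OCC/C=C(\C)CC#C[Si](C)(C)C | intermediate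
7 | (E)-4-methylhept-3-en-6-yn-1-ol | OCC/C=C(\C)CC#C | intermediate
8 | O-zirconated (1E,4E)-alkenylzirconocene chloride from 7 | Cl[Zr](OCC/C=C(\C)C/C=C/[Zr](Cl)(C1C=CC=C1)C1C=CC=C1)(C1C=CC=C1)C1C=CC=C1 | intermediate
9 | (3E,6E)-7-iodo-4-methylhepta-3,6-dien-1-ol | OCC/C=C(\C)C/C=C/I | intermediate
10 | (3E,6E)-7-iodo-4-methylhepta-3,6-dienal | O=CC/C=C(\C)C/C=C/I | intermediate
11 | methyl (5E,8E)-3-hydroxy-9-iodo-6-methyl-2-methylidenenona-5,8-dienoate (racemic at C3) | C=C(C(=O)OC)C(O)C/C=C(\C)C/C=C/I | intermediate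
12 | methyl (2Z,5E,8E)-2-(bromomethyl)-9-iodo-6-methylnona-2,5,8-trienoate | COC(=O)/C(CBr)=C/C/C=C(\C)C/C=C/I | intermediate
13 | (E)-1,1-diethoxybut-2-ene (crotonaldehyde diethyl acetal) | C/C=C/C(OCC)OCC | starting material
14 | (2R,3S)-2-(diethoxymethyl)-3-methyloxirane | C[C@@H]1O[C@H]1C(OCC)OCC | intermediate
15 | 2-(3-chloropropyl)-2-methyl-1,3-dioxolane | CC1(CCCCl)OCCO1 | starting material
16 | [3-(2-methyl-1,3-dioxolan-2-yl)propyl]magnesium chloride | CC1(CCC[Mg]Cl)OCCO1 | intermediate
17 | (2R,3S)-1,1-diethoxy-3-methyl-6-(2-methyl-1,3-dioxolan-2-yl)hexan-2-ol | CCOC(OCC)[C@H](O)[C@@H](C)CCCC1(C)OCCO1 | intermediate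
18 | (2R,3S)-2-hydroxy-3-methyl-7-oxooctanal | O=C[C@H](O)[C@@H](C)CCCC(C)=O | intermediate
19 | methyl (3S,4R,5R,6S)-4,5-dihydroxy-3-[(2E,5E)-6-iodo-3-methylhexa-2,5-dien-1-yl]-6-methyl-2-methylidene-10-oxoundecanoate | COC(=O)C(=C)[C@H](C/C=C(\C)C/C=C/I)[C@@H](O)[C@H](O)[C@@H](C)CCCC(C)=O | intermediate
20 | (4S,5R)-5-[(1R,2S)-1-hydroxy-2-methyl-6-oxoheptyl]-4-[(2E,5E)-6-iodo-3-methylhexa-2,5-dien-1-yl]-3-methylideneoxolan-2-one | C=C1C(=O)O[C@@H]([C@H](O)[C@@H](C)CCCC(C)=O)[C@H]1C/C=C(\C)C/C=C/I | intermediate
21 | (1R,2S)-1-[(2R,3S)-3-[(2E,5E)-6-iodo-3-methylhexa-2,5-dien-1-yl]-4-methylidene-5-oxooxolan-2-yl]-2-methyl-6-oxoheptyl acetate | C=C1C(=O)O[C@@H]([C@H](OC(C)=O)[C@@H](C)CCCC(C)=O)[C@H]1C/C=C(\C)C/C=C/I | intermediate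
22 | (1R,2S)-1-[(2R,3S)-3-{[(2R,3R)-3-[(E)-3-iodoprop-2-en-1-yl]-3-methyloxiran-2-yl]methyl}-4-methylidene-5-oxooxolan-2-yl]-2-methyl-6-oxoheptyl acetate | C=C1C(=O)O[C@@H]([C@H](OC(C)=O)[C@@H](C)CCCC(C)=O)[C@H]1C[C@H]2O[C@]2(C)C/C=C/I | intermediate
23 | CNP0202356.4: (1R,2R,3S,7S,8E,11R,12R,14S)-configured 14-membered carbocycle (numbering of the overview) with a cis-fused α-methylene-γ-butyrolactone across C14–C1, 2-acetoxy, 3-methyl, 7-hydroxy-7-methyl, 8,9-alkene and 11-methyl-11,12-epoxide | C=C1C(=O)O[C@H]2[C@H](OC(C)=O)[C@@H](C)CCC[C@](C)(O)/C=C/C[C@@]3(C)O[C@@H]3C[C@@H]12 | target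

Total step count: 13 steps.
Longest linear sequence: 11 steps (steps 1–7 and 10–13, from 1 and 2); the second fragment takes 2 steps (8 and 9).

Steps most likely to fail

Step 13. Addition of the alkenylchromium to the weakly electrophilic methyl ketone may be so slow that protodemetalation or oligomerisation outruns ring closure, or facial selectivity at C7 may be poor. The fallback sets out from 14 and comes back at 23: the same C7–C8 bond would be closed at the aldehyde oxidation level, where this macrocyclisation is routine, and the methyl group added afterwards. Opening of 14 with pent-4-enylmagnesium bromide and CuI would give (2R,3S)-1,1-diethoxy-3-methyloct-7-en-2-ol F1. Under the conditions of step 10 this would pass through (2R,3S)-2-hydroxy-3-methyloct-7-enal F2 and, with 12, the dihydroxy ester F3 to the hydroxy lactone F4. Acetylation as in step 11 would give the acetate F5, and Shi epoxidation as in step 12 (a terminal vinyl group is much less reactive than the trisubstituted alkene) the epoxide F6. Lemieux–Johnson cleavage of the terminal alkene (OsO4 cat., NaIO4, 2,6-lutidine, dioxane/H2O; the enoate and the alkenyl iodide are electron-poor) would give the aldehyde F7. CrCl2/NiCl2 in DMSO at high dilution would give the macrocyclic secondary allylic alcohol F8 as a mixture of C7 epimers, and Dess–Martin oxidation the 14-membered enone F9. MeMgBr/CeCl3 in THF at −78 °C should add to the ketone from the ring periphery, spare the esters and give 23; C7 is then controlled by an external nucleophile on a macrocyclic enone, a different element from that of step 13.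

Step 10. Chelation control at the aldehyde face may be insufficient, the free α-hydroxy aldehyde may isomerise or oligomerise before it couples, or the six-membered lactone may form through the C2 hydroxyl. The fallback sets out from 17 and 12 and comes back at 20: a protected aldehyde and a Lewis-acid chelate would replace the aqueous Barbier reaction. NaH, 4-methoxybenzyl chloride and Bu4NI in DMF would convert 17 into the 4-methoxybenzyl ether F10, and 2 M HCl in THF would give the α-(4-methoxybenzyloxy) keto aldehyde F11. Bu3SnCl and Zn in THF/aq. NH4Cl would turn 12 into the allylstannane F12. MgBr2·OEt2 in CH2Cl2 at −25 °C would hold the aldehyde and ether oxygens in a five-membered chelate, and SE2′ attack of F12 through an open transition state (chelation-controlled allylstannane addition) should give the syn,syn hydroxy ester F13. p-TsOH would close the lactone F14, in which only one hydroxyl is free, and DDQ in CH2Cl2/pH 7 buffer would release 20.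

Step 12. Facial control may be eroded by a dioxirane formed from the substrate's own methyl ketone, and the basic medium may open or oxidise the α-methylene lactone or hydrolyse the acetate. The fallback sets out from 11 and comes back at 22: the epoxide would be installed before the fragments are joined, when neither the ketone nor the lactone is present. Shi epoxidation of 11 with the D-ketone would give the epoxy alcohol F15, and NBS/Me2S at −20 °C the epoxy allylic bromide F16. Indium coupling of F16 with 18 (made from 17 as in step 10) in THF/pH 7 phosphate buffer would give the epoxy dihydroxy ester F17. Bu2SnO (cat.) in toluene at 60 °C would lactonise it under neutral conditions to the epoxy hydroxy lactone F18; acid must be avoided here because the hydroxyl that becomes the lactone oxygen can open the epoxide in a 5-exo fashion. Acetylation as in step 11 would give 22.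

Further compounds
F1 | step 13 | (2R,3S)-1,1-diethoxy-3-methyloct-7-en-2-ol | CCOC(OCC)[C@H](O)[C@@H](C)CCCC=C
F2 | step 13 | (2R,3S)-2-hydroxy-3-methyloct-7-enal | O=C[C@H](O)[C@@H](C)CCCC=C
F3 | step 13 | methyl (3S,4R,5R,6S)-4,5-dihydroxy-3-[(2E,5E)-6-iodo-3-methylhexa-2,5-dien-1-yl]-6-methyl-2-methylideneundec-10-enoate | COC(=O)C(=C)[C@H](C/C=C(\C)C/C=C/I)[C@@H](O)[C@H](O)[C@@H](C)CCCC=C
F4 | step 13 | (4S,5R)-5-[(1R,2S)-1-hydroxy-2-methylhept-6-en-1-yl]-4-[(2E,5E)-6-iodo-3-methylhexa-2,5-dien-1-yl]-3-methylideneoxolan-2-one | C=C1C(=O)O[C@@H]([C@H](O)[C@@H](C)CCCC=C)[C@H]1C/C=C(\C)C/C=C/I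
F5 | step 13 | (1R,2S)-1-[(2R,3S)-3-[(2E,5E)-6-iodo-3-methylhexa-2,5-dien-1-yl]-4-methylidene-5-oxooxolan-2-yl]-2-methylhept-6-en-1-yl acetate | C=C1C(=O)O[C@@H]([C@H](OC(C)=O)[C@@H](C)CCCC=C)[C@H]1C/C=C(\C)C/C=C/I
F6 | step 13 | (1R,2S)-1-[(2R,3S)-3-{[(2R,3R)-3-[(E)-3-iodoprop-2-en-1-yl]-3-methyloxiran-2-yl]methyl}-4-methylidene-5-oxooxolan-2-yl]-2-methylhept-6-en-1-yl acetate | C=C1C(=O)O[C@@H]([C@H](OC(C)=O)[C@@H](C)CCCC=C)[C@H]1C[C@H]2O[C@]2(C)C/C=C/I
F7 | step 13 | (1R,2S)-1-[(2R,3S)-3-{[(2R,3R)-3-[(E)-3-iodoprop-2-en-1-yl]-3-methyloxiran-2-yl]methyl}-4-methylidene-5-oxooxolan-2-yl]-2-methyl-6-oxohexyl acetate | C=C1C(=O)O[C@@H]([C@H](OC(C)=O)[C@@H](C)CCCC=O)[C@H]1C[C@H]2O[C@]2(C)C/C=C/I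
F8 | step 13 | 7-demethyl analogue of 23 with a secondary C7 hydroxyl (both C7 epimers) | C=C1C(=O)O[C@H]2[C@H](OC(C)=O)[C@@H](C)CCCC(O)/C=C/C[C@@]3(C)O[C@@H]3C[C@@H]12
F9 | step 13 | 7-demethyl-7-oxo analogue of 23 (14-membered enone) | C=C1C(=O)O[C@H]2[C@H](OC(C)=O)[C@@H](C)CCCC(=O)/C=C/C[C@@]3(C)O[C@@H]3C[C@@H]12
F10 | step 10 | 1-({[(2R,3S)-1,1-diethoxy-3-methyl-6-(2-methyl-1,3-dioxolan-2-yl)hexan-2-yl]oxy}methyl)-4-methoxybenzene | CCOC(OCC)[C@H](OCc1ccc(OC)cc1)[C@@H](C)CCCC2(C)OCCO2
F11 | step 10 | (2R,3S)-2-[(4-methoxybenzyl)oxy]-3-methyl-7-oxooctanal | O=C[C@H](OCc1ccc(OC)cc1)[C@@H](C)CCCC(C)=O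
F12 | step 10 | methyl (2Z,5E,8E)-9-iodo-6-methyl-2-[(tributylstannyl)methyl]nona-2,5,8-trienoate | CCCC[Sn](CCCC)(CCCC)C/C(C(=O)OC)=C\C/C=C(\C)C/C=C/I
F13 | step 10 | methyl (3S,4R,5R,6S)-4-hydroxy-3-[(2E,5E)-6-iodo-3-methylhexa-2,5-dien-1-yl]-5-[(4-methoxybenzyl)oxy]-6-methyl-2-methylidene-10-oxoundecanoate | COC(=O)C(=C)[C@H](C/C=C(\C)C/C=C/I)[C@@H](O)[C@H](OCc1ccc(OC)cc1)[C@@H](C)CCCC(C)=O
F14 | step 10 | (4S,5R)-4-[(2E,5E)-6-iodo-3-methylhexa-2,5-dien-1-yl]-5-{(1R,2S)-1-[(4-methoxybenzyl)oxy]-2-methyl-6-oxoheptyl}-3-methylideneoxolan-2-one | C=C1C(=O)O[C@@H]([C@H](OCc2ccc(OC)cc2)[C@@H](C)CCCC(C)=O)[C@H]1C/C=C(\C)C/C=C/I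
F15 | step 12 | methyl 3-hydroxy-4-{(2R,3R)-3-[(E)-3-iodoprop-2-en-1-yl]-3-methyloxiran-2-yl}-2-methylidenebutanoate | C=C(C(=O)OC)C(O)C[C@H]1O[C@]1(C)C/C=C/I
F16 | step 12 | methyl (2Z)-2-(bromomethyl)-4-{(2R,3R)-3-[(E)-3-iodoprop-2-en-1-yl]-3-methyloxiran-2-yl}but-2-enoate | COC(=O)/C(CBr)=C/C[C@H]1O[C@]1(C)C/C=C/I
F17 | step 12 | methyl (3S,4R,5R,6S)-4,5-dihydroxy-3-({(2R,3R)-3-[(E)-3-iodoprop-2-en-1-yl]-3-methyloxiran-2-yl}methyl)-6-methyl-2-methylidene-10-oxoundecanoate | COC(=O)C(=C)[C@H](C[C@H]1O[C@]1(C)C/C=C/I)[C@@H](O)[C@H](O)[C@@H](C)CCCC(C)=O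
F18 | step 12 | (4S,5R)-5-[(1R,2S)-1-hydroxy-2-methyl-6-oxoheptyl]-4-({(2R,3R)-3-[(E)-3-iodoprop-2-en-1-yl]-3-methyloxiran-2-yl}methyl)-3-methylideneoxolan-2-one | C=C1C(=O)O[C@@H]([C@H](O)[C@@H](C)CCCC(C)=O)[C@H]1C[C@H]2O[C@]2(C)C/C=C/I
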